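**Retrosynthetic overview**
1. The target comes from its bis-silyl ether. The cyclohexenone, the only carbocycle, is closed last by ring-closing metathesis across C1=C6 of an acyclic triene diester.
2. The C7/C1 enone arm comes from an alkenyllithium added to a γ-lactone carbonyl (C2). The lactone masks O5, so O3 is esterified first and O5 (angelate) after ring opening.
3. The α-hydroxy-γ-lactone (C3 set) comes from a Z-enol carbamate by hydroxyl-directed epoxidation, cyclisation and oxidation.
4. The key C4–C5 bond joins a chiral homoenolate equivalent (lithiated, then titanated allyl carbamate with (+)-sparteine) to acrolein. It links the β-carbon of the C2 carbonyl to an aldehyde carbon, two sites that are both acceptors, and sets C4 and C5 together.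
5. Ring order: a temporary oxolane forms (step 3), becomes the lactone (step 4) and is opened (step 9). The cyclohexenone forms in step 11.

Assumption and labels: C1 bears CH2OH (C7), C2 is the ketone, C3 carries the hydroxytiglate (O3), C4 the isopropyl group, C5 the angelate (O5) and C6 is the ring =CH. Compounds 1, 2, 4, 11, 12, 16, 20 and (+)-sparteine are taken as commercial.

Step 1
Reactants: 1 (E)-4-methylpent-2-en-1-ol; 2 N,N-diisopropylcarbamoyl chloride
Product: 3 (E)-4-methylpent-2-en-1-yl N,N-diisopropylcarbamate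
Conditions: NaH, THF, 0 °C to reflux
Reagents that add atoms: none
Why: Nucleophilic acyl substitution of the sodium alkoxide on the carbamoyl chloride gives the hindered carbamate that will direct and stabilise the alpha-oxy carbanion, and no stereocentre is formed.

Step 2
Reactants: 3 (E)-4-methylpent-2-en-1-yl N,N-diisopropylcarbamate; 4 acrolein
Product: 7 (1Z,3R,4S)-4-hydroxy-3-isopropylhexa-1,5-dien-1-yl N,N-diisopropylcarbamate, via lithio carbamate 5 (not isolated), via allyltitanium 6 (not isolated)
Conditions: n-BuLi, (+)-sparteine, toluene, −78 °C; Ti(OiPr)4, −78 °C; 4, −78 °C; aq NH4Cl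
Reagents that add atoms: none
Why: Hoppe asymmetric homoaldol reaction: n-BuLi/(+)-sparteine removes the pro-R proton next to oxygen, Ti(OiPr)4 replaces lithium with inversion, and the allyltitanium, a chiral homoenolate (d3) equivalent, attacks the acrolein carbonyl carbon through its gamma carbon in a chair Zimmerman–Traxler transition state with isopropyl and vinyl equatorial and the carbamoyloxy group axial, so the C4–C5 bond, both stereocentres (anti, 3R,4S) and the Z-enol carbamate are set in one operation.

Step 3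
Reactants: 7 (1Z,3R,4S)-4-hydroxy-3-isopropylhexa-1,5-dien-1-yl N,N-diisopropylcarbamate
Product: 9 (2S,3S,4R,5S)-3-hydroxy-4-isopropyl-5-vinyloxolan-2-yl N,N-diisopropylcarbamate, via epoxide 8 (not isolated)
Conditions: VO(acac)2 (5 mol %), t-BuOOH, CH2Cl2, 0 °C to rt; then camphorsulfonic acid (cat.)
Reagents that add atoms: tert-butyl hydroperoxide, CC(C)(C)OO
Why: Hydroxyl-directed vanadium-catalysed epoxidation of a homoallylic alcohol: the vanadate ester at O5 delivers oxygen to the electron-rich C2=C3 bond through a chair transition state with vinyl, isopropyl and the alkenyl carbon all equatorial and H4 eclipsing the Z-alkene (minimal A1,3 strain), which fixes C3 as S (O3 syn to O5), after which O5 opens the labile epoxide at its acetal-like carbon C2 to close the oxolane and leave O3 as the only free hydroxyl (the anomeric centre drawn is erased in step 4).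

Step 4
Reactants: 9 (2S,3S,4R,5S)-3-hydroxy-4-isopropyl-5-vinyloxolan-2-yl N,N-diisopropylcarbamate
Product: 10 (3S,4R,5S)-3-hydroxy-4-isopropyl-5-vinyloxolan-2-one
Conditions: mCPBA (1.5 equiv), BF3·OEt2 (0.5 equiv), CH2Cl2, 0 °C to rt
Reagents that add atoms: 3-chloroperbenzoic acid (mCPBA), O=C(OO)c1cccc(Cl)c1
Why: Grieco-type peracid oxidation of a cyclic acetal: BF3 ionises the anomeric carbamate, mCPBA traps the oxocarbenium ion and the peroxy acetal fragments to the lactone, which erases the anomeric centre and leaves C3, C4, C5, the free hydroxyl and the slow-reacting monosubstituted alkene untouched.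

Step 5
Reactants: 11 (tert-butyldimethylsilyloxy)acetaldehyde; 12 ethyl 2-(triphenylphosphoranylidene)propanoate
Product: 13 ethyl (E)-4-(tert-butyldimethylsilyloxy)-2-methylbut-2-enoate
Conditions: CH2Cl2, rt
Reagents that add atoms: none
Why: Wittig olefination with a stabilised alpha-branched ylide gives the E-trisubstituted enoate (typically above 95:5) under neutral conditions that spare the silyl ether.

Step 6
Reactants: 13 ethyl (E)-4-(tert-butyldimethylsilyloxy)-2-methylbut-2-enoate
Product: 14 (E)-4-(tert-butyldimethylsilyloxy)-2-methylbut-2-enoic acid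
Conditions: LiOH, THF/MeOH/H2O, rt; then cold 1 M HCl to pH 4
Reagents that add atoms: lithium hydroxide, [Li+].[OH-]
Why: Saponification of the unhindered ethyl ester leaves the primary silyl ether and the alkene geometry intact, and cold acidification frees the acid.

Step 7
Reactants: 10 (3S,4R,5S)-3-hydroxy-4-isopropyl-5-vinyloxolan-2-one; 14 (E)-4-(tert-butyldimethylsilyloxy)-2-methylbut-2-enoic acid
Product: 15 (3S,4S,5S)-4-isopropyl-2-oxo-5-vinyloxolan-3-yl (E)-4-(tert-butyldimethylsilyloxy)-2-methylbut-2-enoate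
Conditions: DCC, DMAP (cat.), CH2Cl2, 0 °C to rt
Reagents that add atoms: none
Why: Steglich esterification acylates the only free hydroxyl (O3) with retention at C3 while O5 is masked as the lactone oxygen, so the two secondary oxygens are differentiated without protecting groups.

Step 8
Reactants: 16 2-bromoprop-2-en-1-ol
Product: 17 (2-bromoallyloxy)(tert-butyl)dimethylsilane
Conditions: NaH, TBSCl, THF, 0 °C
Reagents that add atoms: tert-butyldimethylsilyl chloride (TBSCl), CC(C)(C)[Si](C)(C)Cl
Why: Silylation of the sodium alkoxide protects the future C7 hydroxyl so that the bromide can undergo halogen–lithium exchange.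

Step 9
Reactants: 15 (3S,4S,5S)-4-isopropyl-2-oxo-5-vinyloxolan-3-yl (E)-4-(tert-butyldimethylsilyloxy)-2-methylbut-2-enoate; 17 (2-bromoallyloxy)(tert-butyl)dimethylsilane
Product: 19 (4S,5S,6S)-2-[(tert-butyldimethylsilyloxy)methyl]-6-hydroxy-5-isopropyl-3-oxoocta-1,7-dien-4-yl (E)-4-(tert-butyldimethylsilyloxy)-2-methylbut-2-enoate, via alkenyllithium 18 (not isolated)
Conditions: 17, t-BuLi (2 equiv), Et2O, −78 °C; then 15, THF, −90 °C; AcOH quench at −90 °C
Reagents that add atoms: none
Why: Bromine–lithium exchange gives an alkenyllithium that adds once to the lactone carbonyl, which ring strain and the alpha-acyloxy group make far more electrophilic than the hindered conjugated side-chain ester, and the tetrahedral lithium hemiketal survives at −90 °C until the acidic quench, so over-addition, acyl migration and epimerisation at C3 are suppressed and O5 is released as the free alcohol.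

Step 10
Reactants: 19 (4S,5S,6S)-2-[(tert-butyldimethylsilyloxy)methyl]-6-hydroxy-5-isopropyl-3-oxoocta-1,7-dien-4-yl (E)-4-(tert-butyldimethylsilyloxy)-2-methylbut-2-enoate; 20 angelic acid, (Z)-2-methylbut-2-enoic acid
Product: 22 (4S,5S,6S)-2-[(tert-butyldimethylsilyloxy)methyl]-5-isopropyl-6-[(Z)-2-methylbut-2-enoyloxy]-3-oxoocta-1,7-dien-4-yl (E)-4-(tert-butyldimethylsilyloxy)-2-methylbut-2-enoate, via mixed anhydride 21 (not isolated)
Conditions: 20, 2,4,6-trichlorobenzoyl chloride, Et3N, toluene, rt; then 19, 75 °C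
Reagents that add atoms: none
Why: Yamaguchi-type mixed-anhydride esterification run without DMAP transfers the angeloyl group without Z-to-E isomerisation and acylates O5 with retention at C5.

Step 11
Reactants: 22 (4S,5S,6S)-2-[(tert-butyldimethylsilyloxy)methyl]-5-isopropyl-6-[(Z)-2-methylbut-2-enoyloxy]-3-oxoocta-1,7-dien-4-yl (E)-4-(tert-butyldimethylsilyloxy)-2-methylbut-2-enoate
Product: 23 bis(tert-butyldimethylsilyl) ether of the target, (4S,5S,6S)-configured cyclohex-2-en-1-one
Conditions: second-generation Hoveyda–Grubbs catalyst (10 mol %), toluene (2 mM), 80 °C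
Reagents that add atoms: none
Why: Ring-closing metathesis initiates at the monosubstituted C6 alkene and closes onto the 1,1-disubstituted enone alkene to give the six-membered trisubstituted enone with loss of ethylene, while the trisubstituted electron-poor angelate and hydroxytiglate alkenes are inert and no stereocentre is affected.

Step 12
Reactants: 23 bis(tert-butyldimethylsilyl) ether of the target
Product: 24 (4S,5S,6S)-2-(hydroxymethyl)-6-[(E)-4-hydroxy-2-methylbut-2-enoyloxy]-5-isopropyl-4-[(Z)-2-methylbut-2-enoyloxy]cyclohex-2-en-1-one (CNP0281432.2)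
Conditions: HF·pyridine, pyridine, THF, 0 °C to rt
Reagents that add atoms: none
Why: Fluoride-mediated desilylation under buffered, weakly acidic conditions cleaves both primary allylic silyl ethers without ester cleavage, acyl migration, epimerisation at C3 or elimination of the C5 angelate.

**Compound list**
1 | (E)-4-methylpent-2-en-1-ol | CC(C)/C=C/CO | starting material
2 | N,N-diisopropylcarbamoyl chloride | CC(C)N(C(C)C)C(=O)Cl | starting material
3 | (E)-4-methylpent-2-en-1-yl N,N-diisopropylcarbamate | CC(C)/C=C/COC(=O)N(C(C)C)C(C)C | intermediate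
4 | acrolein | C=CC=O | starting material
5 | (1R,2E)-1-lithio-4-methylpent-2-en-1-yl N,N-diisopropylcarbamate, (+)-sparteine complex | [Li][C@@H](OC(=O)N(C(C)C)C(C)C)/C=C/C(C)C | intermediate
6 | (1S,2E)-4-methyl-1-(triisopropoxytitanio)pent-2-en-1-yl N,N-diisopropylcarbamate | CC(C)O[Ti](OC(C)C)(OC(C)C)[C@H](OC(=O)N(C(C)C)C(C)C)/C=C/C(C)C | intermediate
7 | (1Z,3R,4S)-4-hydroxy-3-isopropylhexa-1,5-dien-1-yl N,N-diisopropylcarbamate | C=C[C@H](O)[C@H](C(C)C)/C=C\OC(=O)N(C(C)C)C(C)C | intermediate
8 | cis C2–C3 epoxide of 7, oxygen on the face syn to the C5 hydroxyl | C=C[C@H](O)[C@H](C(C)C)[C@@H]1O[C@@H]1OC(=O)N(C(C)C)C(C)C | intermediate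
9 | (2S,3S,4R,5S)-3-hydroxy-4-isopropyl-5-vinyloxolan-2-yl N,N-diisopropylcarbamate | C=C[C@@H]1O[C@@H](OC(=O)N(C(C)C)C(C)C)[C@@H](O)[C@H]1C(C)C | intermediate
10 | (3S,4R,5S)-3-hydroxy-4-isopropyl-5-vinyloxolan-2-one | C=C[C@@H]1OC(=O)[C@@H](O)[C@H]1C(C)C | intermediate
11 | (tert-butyldimethylsilyloxy)acetaldehyde | CC(C)(C)[Si](C)(C)OCC=O | starting material
12 | ethyl 2-(triphenylphosphoranylidene)propanoate | CCOC(=O)C(C)=P(c1ccccc1)(c1ccccc1)c1ccccc1 | starting material
13 | ethyl (E)-4-(tert-butyldimethylsilyloxy)-2-methylbut-2-enoate | CCOC(=O)/C(C)=C/CO[Si](C)(C)C(C)(C)C | intermediate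
14 | (E)-4-(tert-butyldimethylsilyloxy)-2-methylbut-2-enoic acid | OC(=O)/C(C)=C/CO[Si](C)(C)C(C)(C)C | intermediate
15 | (3S,4S,5S)-4-isopropyl-2-oxo-5-vinyloxolan-3-yl (E)-4-(tert-butyldimethylsilyloxy)-2-methylbut-2-enoate | C=C[C@@H]1OC(=O)[C@@H](OC(=O)/C(C)=C/CO[Si](C)(C)C(C)(C)C)[C@H]1C(C)C | intermediate
16 | 2-bromoprop-2-en-1-ol | OCC(Br)=C | starting material
17 | (2-bromoallyloxy)(tert-butyl)dimethylsilane | C=C(Br)CO[Si](C)(C)C(C)(C)C | intermediate
18 | [3-(tert-butyldimethylsilyloxy)prop-1-en-2-yl]lithium | [Li]C(=C)CO[Si](C)(C)C(C)(C)C | intermediate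
19 | (4S,5S,6S)-2-[(tert-butyldimethylsilyloxy)methyl]-6-hydroxy-5-isopropyl-3-oxoocta-1,7-dien-4-yl (E)-4-(tert-butyldimethylsilyloxy)-2-methylbut-2-enoate | C=C[C@H](O)[C@H](C(C)C)[C@H](OC(=O)/C(C)=C/CO[Si](C)(C)C(C)(C)C)C(=O)C(=C)CO[Si](C)(C)C(C)(C)C | intermediate
20 | angelic acid, (Z)-2-methylbut-2-enoic acid | C/C=C(/C)C(=O)O | starting material
21 | (Z)-2-methylbut-2-enoic 2,4,6-trichlorobenzoic anhydride | C/C=C(/C)C(=O)OC(=O)c1c(Cl)cc(Cl)cc1Cl | intermediate
22 | (4S,5S,6S)-2-[(tert-butyldimethylsilyloxy)methyl]-5-isopropyl-6-[(Z)-2-methylbut-2-enoyloxy]-3-oxoocta-1,7-dien-4-yl (E)-4-(tert-butyldimethylsilyloxy)-2-methylbut-2-enoate | C/C=C(/C)C(=O)O[C@H]([C@H](C(C)C)[C@H](OC(=O)/C(C)=C/CO[Si](C)(C)C(C)(C)C)C(=O)C(=C)CO[Si](C)(C)C(C)(C)C)C=C | intermediate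
23 | bis(tert-butyldimethylsilyl) ether of the target, (4S,5S,6S) | C/C=C(/C)C(=O)O[C@H]1C=C(CO[Si](C)(C)C(C)(C)C)C(=O)[C@@H](OC(=O)/C(C)=C/CO[Si](C)(C)C(C)(C)C)[C@H]1C(C)C | intermediate
24 | (4S,5S,6S)-2-(hydroxymethyl)-6-[(E)-4-hydroxy-2-methylbut-2-enoyloxy]-5-isopropyl-4-[(Z)-2-methylbut-2-enoyloxy]cyclohex-2-en-1-one | C/C=C(/C)C(=O)O[C@H]1C=C(CO)C(=O)[C@@H](OC(=O)/C(C)=C/CO)[C@H]1C(C)C | target

Total step count: 12. Longest linear sequence: 9 (steps 1, 2, 3, 4, 7, 9, 10, 11, 12).

**Steps most likely to fail**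

Step 2. The enantioselectivity of the sparteine-mediated lithiation is well established for the crotyl carbamate but untested with the isopropyl group. The fallback sets out from 3 and comes back at 7, replacing asymmetric deprotonation by resolution. Compound 3 is lithiated with n-BuLi/TMEDA, titanated with Ti(OiPr)4 and added to 4 to give the racemic anti-(Z)-homoaldol adduct F1. Candida antarctica lipase B with vinyl acetate in hexane then acetylates the (3S,4R) enantiomer to the (3S,4R)-acetate F2. Unreacted 7 is separated by chromatography.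

Step 4. Ionisation of an anomeric carbamate next to a free hydroxyl may be slow, or the peracid may attack the vinyl group. The fallback sets out from 9 and comes back at 10, replacing peracid fragmentation by hydrolysis and selective hemiacetal oxidation. Aqueous trifluoroacetic acid in THF cleaves the anomeric carbamate to the lactol F3. Ag2CO3 on Celite in hot toluene then oxidises only the hemiacetal hydroxyl to the lactone.

Step 9. The alkenyllithium may attack the side-chain ester, or it may deprotonate C3 and scramble that centre. The fallback sets out from 10 and comes back at 22, moving the O3 esterification after the organolithium step.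
- Compound 10 is silylated (Et3SiCl, imidazole) to the triethylsilyl ether F4.
- Alkenyllithium 18 adds to this ester-free lactone to give the hydroxy enone F5.
- Mixed anhydride 21 acylates O5 to give the angelate F6.
- PPTS in methanol removes only the triethylsilyl group to give the alpha-hydroxy enone F7.
- DCC/DMAP coupling of F7 with 14 delivers 22.

**Further compounds**
F1 | step 2 | racemic anti-(1Z)-4-hydroxy-3-isopropylhexa-1,5-dien-1-yl N,N-diisopropylcarbamate | C=CC(O)C(C(C)C)/C=C\OC(=O)N(C(C)C)C(C)C
F2 | step 2 | (1Z,3S,4R)-4-acetoxy-3-isopropylhexa-1,5-dien-1-yl N,N-diisopropylcarbamate | C=C[C@@H](OC(C)=O)[C@@H](C(C)C)/C=C\OC(=O)N(C(C)C)C(C)C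
F3 | step 4 | (3S,4R,5S)-4-isopropyl-5-vinyloxolane-2,3-diol (anomeric mixture) | C=C[C@@H]1OC(O)[C@@H](O)[C@H]1C(C)C
F4 | step 9 | (3S,4S,5S)-4-isopropyl-3-(triethylsilyloxy)-5-vinyloxolan-2-one | C=C[C@@H]1OC(=O)[C@@H](O[Si](CC)(CC)CC)[C@H]1C(C)C
F5 | step 9 | (4S,5S,6S)-2-[(tert-butyldimethylsilyloxy)methyl]-6-hydroxy-5-isopropyl-4-(triethylsilyloxy)octa-1,7-dien-3-one | C=C[C@H](O)[C@H](C(C)C)[C@H](O[Si](CC)(CC)CC)C(=O)C(=C)CO[Si](C)(C)C(C)(C)C
F6 | step 9 | O5 angelate of F5 | C/C=C(/C)C(=O)O[C@H]([C@H](C(C)C)[C@H](O[Si](CC)(CC)CC)C(=O)C(=C)CO[Si](C)(C)C(C)(C)C)C=C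
F7 | step 9 | O5 angelate with free C3 hydroxyl | C/C=C(/C)C(=O)O[C@H]([C@H](C(C)C)[C@H](O)C(=O)C(=C)CO[Si](C)(C)C(C)(C)C)C=C
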